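## Retrosynthetic overview

1. Target ⇐ bis-acetylation of the 8-hydroxy/20-hydroxy acid; ArCO2H ⇐ sterically directed C–H borylation/carboxylation; CH2OH ⇐ C1 methyl ester, with C1 set by equilibration to the 1,4-trans epimer.
2. Side chain ⇐ B-alkyl Suzuki coupling (C13–C14) on a but-3-en-2-yl group ⇐ CuH hydroallylation of a 1,2-dihydronaphthalene with E-crotyl phosphate (C4–C11 bond, C4 and C11 stereocentres).
3. Dihydronaphthalene ⇐ tetralone ⇐ Friedel–Crafts closure of a dimethyl 2-arylglutarate.
4. 2-Arylglutarate ⇐ key skeletal step: iodine(III)-mediated oxidative 1,2-aryl shift of an aryl ketone (ArCO–CH2R → ArCH(R)–CO2Me) ⇐ ortho-lithiated anisole + glutaric anhydride.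
5. Ring order: the benzene ring is bought (anisole); the one carbocycle is closed after the 1,2-shift; the anisole methyl is the only protecting group.

Assumption: serrulatane locants are used in the comments (C1 = ring CH bearing C20, C4 = ring CH bearing the side chain, C11 = side-chain CH(CH3), C8 = ArO carbon, C6 = ArCO2H carbon); one step = one isolated product.

## Route

Step 1
Reactants: 1 anisole; 2 glutaric anhydride
Product: 4 keto acid 5-(2-methoxyphenyl)-5-oxopentanoic acid, via 2-methoxyphenyllithium 3 (not isolated)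
Conditions: n-BuLi, TMEDA, Et2O, 0 °C → rt; then add to 2 (1.5 equiv), THF, −78 °C; aq. HCl
Reagents that add atoms: none
Why: OMe-directed ortho-lithiation followed by mono-acylation of the aryllithium with the cyclic anhydride (the carboxylate released on ring opening suppresses a second addition at −78 °C) fixes the C8/C8a substitution pattern; no stereocentre.

Step 2
Reactants: 4 keto acid
Product: 5 dimethyl 2-(2-methoxyphenyl)pentanedioate (racemic)
Conditions: PhI(OAc)2 (1.2 equiv), HC(OMe)3, conc. H2SO4 (2 equiv), MeOH, 60 °C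
Reagents that add atoms: trimethyl orthoformate, COC(OC)OC; methanol, CO
Why: Iodine(III)-mediated oxidative 1,2-aryl migration of an alkyl aryl ketone (iodination of the methyl enol ether, then shift of the electron-rich o-anisyl group through a phenonium ion) moves the arene from the carbonyl carbon (future C20) to the α-carbon (future C1), with Fischer esterification of the remote acid; C1 is formed racemic and is deliberately kept epimerisable.

Step 3
Reactants: 5 diester
Product: 6 methyl 8-methoxy-4-oxo-1,2,3,4-tetrahydronaphthalene-1-carboxylate (racemic)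
Conditions: TfOH (5 equiv), ClCH2CH2Cl, 70 °C
Reagents that add atoms: none
Why: Intramolecular Friedel–Crafts acylation by the remote ester closes the six-membered ring at the only free position ortho to the side chain (C4a), since the α-aryl ester could only form a four-membered ring.

Step 4
Reactants: 6 keto ester
Product: 8 methyl 8-methoxy-1,2-dihydronaphthalene-1-carboxylate (racemic), via hydroxy ester 7 (not isolated)
Conditions: NaBH4, MeOH, 0 °C; work-up; then TsOH·H2O (5 mol%), PhMe, 90 °C, Dean–Stark
Reagents that add atoms: none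
Why: Chemoselective ketone reduction and acid-catalysed E1 dehydration of the benzylic alcohol give the C3=C4 styrene-type alkene; C1 stays racemic.

Step 5
Reactants: 9 (E)-but-2-en-1-ol
Product: 10 diethyl (E)-but-2-en-1-yl phosphate
Conditions: (EtO)2P(O)Cl, Et3N, DMAP (cat.), CH2Cl2, 0 °C
Reagents that add atoms: diethyl chlorophosphate, CCOP(=O)(Cl)OCC
Why: O-phosphorylation of a primary allylic alcohol, with the E geometry untouched.

Step 6
Reactants: 8 dihydronaphthalene ester; 10 E-crotyl phosphate (1.5 equiv)
Product: 11 methyl (1RS,4S)-4-[(2S)-but-3-en-2-yl]-8-methoxy-1,2,3,4-tetrahydronaphthalene-1-carboxylate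
Conditions: Cu(OAc)2 (5 mol%), (S)-DTBM-SEGPHOS (5.5 mol%), (MeO)2MeSiH (3 equiv), LiOtBu (2.5 equiv), THF, rt → 40 °C; aq. NH4Cl
Reagents that add atoms: none
Why: Proposed new method: ligand-bound CuH adds syn across the cyclic styrene to give the benzylic C4–Cu species with ligand-controlled face selectivity (the ligand enantiomer is assigned by analogy with CuH hydrofunctionalisation of styrenes), and this alkylcopper undergoes stereoretentive anti-SN2′ substitution on the E-crotyl phosphate, forming C4–C11 and setting C11 in the ordered Cu(III)-allyl transition state; the closest known reactions are the CuH-catalysed enantioselective hydroallylation of vinylarenes with allyl phosphates and the Cu–alkyl SN2′ coupling with E-γ-substituted allylic phosphates that gives vicinal stereocentres, neither shown for a cyclic β-substituted styrene with a crotyl electrophile; C1 epimerises under the base and is corrected in step 7.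

Step 7
Reactants: 11 butenyl ester; 12 1-bromo-2-methylprop-1-ene
Product: 14 methyl (1R,4S)-8-methoxy-4-[(2S)-6-methylhept-5-en-2-yl]-1,2,3,4-tetrahydronaphthalene-1-carboxylate, via alkylborane 13 (not isolated)
Conditions: 9-BBN, THF, 0 °C → rt; then 12, PdCl2(dppf) (5 mol%), NaOMe (3 equiv), THF/MeOH, 65 °C, 16 h
Reagents that add atoms: none
Why: Anti-Markovnikov hydroboration of the only terminal alkene and B-alkyl Suzuki–Miyaura coupling complete the side chain without touching C4/C11, while methoxide equilibrates the α-aryl methyl ester to the trans (1R) epimer, in which the ester (peri to 8-OMe) and the C4 side chain (peri to H-5) are both pseudoaxial.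

Step 8
Reactants: 14 ester
Product: 16 (5R,8S)-4-methoxy-5-(methoxycarbonyl)-8-[(2S)-6-methylhept-5-en-2-yl]-5,6,7,8-tetrahydronaphthalene-2-carboxylic acid, via aryl pinacol boronate 15 (not isolated)
Conditions: [Ir(cod)OMe]2 (1.5 mol%), dtbpy (3 mol%), B2pin2 (1.0 equiv), THF, 80 °C; evaporate; then (IPr)CuCl (5 mol%), CsF (3 equiv), CO2 (1 atm), DMF, 90 °C; aq. HCl
Reagents that add atoms: bis(pinacolato)diboron (boryl group of 15 only), CC1(C)OB(OC1(C)C)B1OC(C)(C)C(C)(C)O1; carbon dioxide, O=C=O
Why: Sterically controlled Ir-catalysed C–H borylation goes to the only aromatic C–H without an ortho substituent (C6), and Cu-catalysed carboxylation of the aryl boronate with CO2 gives the acid; no stereocentre is formed and C1 stays at its equilibrium ratio.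

Step 9
Reactants: 16 acid ester
Product: 18 (5R,8S)-4-hydroxy-5-(hydroxymethyl)-8-[(2S)-6-methylhept-5-en-2-yl]-5,6,7,8-tetrahydronaphthalene-2-carboxylic acid, via methyl ether alcohol 17 (not isolated)
Conditions: LiEt3BH (8 equiv), THF, 0 °C, 1 h; then 67 °C, 24 h; MeOH, aq. HCl
Reagents that add atoms: none
Why: Super-Hydride reduces the aliphatic methyl ester at 0 °C (fixing C1 as CH–CH2OH without enolisation) and at reflux cleaves the aryl methyl ether by SN2 hydride attack on the O-methyl group (hydride-promoted demethylation), while the lithium carboxylate and the trisubstituted alkene are inert; the minor C1 epimer is removed by chromatography here.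

Step 10
Reactants: 18 dihydroxy acid
Product: 19 (5R,8S)-4-acetoxy-5-(acetoxymethyl)-8-[(2S)-6-methylhept-5-en-2-yl]-5,6,7,8-tetrahydronaphthalene-2-carboxylic acid (target)
Conditions: Ac2O (5 equiv), pyridine, DMAP (cat.), 0 °C → rt; then H2O/THF, rt; aq. HCl
Reagents that add atoms: acetic anhydride, CC(=O)OC(C)=O
Why: Acylation of the phenol and the primary alcohol, with the mixed anhydride at the benzoic acid hydrolysed selectively on aqueous work-up; no stereocentre is touched.

## Compound list

1 | anisole | COc1ccccc1 | starting material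
2 | glutaric anhydride | O=C1CCCC(=O)O1 | starting material
3 | 2-methoxyphenyllithium | [Li]c1ccccc1OC | intermediate
4 | 5-(2-methoxyphenyl)-5-oxopentanoic acid | COc1ccccc1C(=O)CCCC(=O)O | intermediate
5 | dimethyl 2-(2-methoxyphenyl)pentanedioate (racemic) | COC(=O)CCC(C(=O)OC)c1ccccc1OC | intermediate
6 | methyl 8-methoxy-4-oxo-1,2,3,4-tetrahydronaphthalene-1-carboxylate (racemic) | COC(=O)C1CCC(=O)c2cccc(OC)c12 | intermediate
7 | methyl 4-hydroxy-8-methoxy-1,2,3,4-tetrahydronaphthalene-1-carboxylate (diastereomer mixture) | COC(=O)C1CCC(O)c2cccc(OC)c12 | intermediate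
8 | methyl 8-methoxy-1,2-dihydronaphthalene-1-carboxylate (racemic) | COC(=O)C1CC=Cc2cccc(OC)c12 | intermediate
9 | (E)-but-2-en-1-ol | C/C=C/CO | starting material
10 | diethyl (E)-but-2-en-1-yl phosphate | C/C=C/COP(=O)(OCC)OCC | intermediate
11 | methyl (1RS,4S)-4-[(2S)-but-3-en-2-yl]-8-methoxy-1,2,3,4-tetrahydronaphthalene-1-carboxylate | COC(=O)C1CC[C@@H]([C@@H](C)C=C)c2cccc(OC)c12 | intermediate
12 | 1-bromo-2-methylprop-1-ene | CC(C)=CBr | starting material
13 | methyl (1RS,4S)-4-[(2S)-4-(9-borabicyclo[3.3.1]nonan-9-yl)butan-2-yl]-8-methoxy-1,2,3,4-tetrahydronaphthalene-1-carboxylate | COC(=O)C1CC[C@@H]([C@@H](C)CCB2C3CCCC2CCC3)c2cccc(OC)c12 | intermediate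
14 | methyl (1R,4S)-8-methoxy-4-[(2S)-6-methylhept-5-en-2-yl]-1,2,3,4-tetrahydronaphthalene-1-carboxylate | COC(=O)[C@@H]1CC[C@@H]([C@@H](C)CCC=C(C)C)c2cccc(OC)c12 | intermediate
15 | methyl (1R,4S)-8-methoxy-4-[(2S)-6-methylhept-5-en-2-yl]-6-(4,4,5,5-tetramethyl-1,3,2-dioxaborolan-2-yl)-1,2,3,4-tetrahydronaphthalene-1-carboxylate | COC(=O)[C@@H]1CC[C@@H]([C@@H](C)CCC=C(C)C)c2cc(B3OC(C)(C)C(C)(C)O3)cc(OC)c12 | intermediate
16 | (5R,8S)-4-methoxy-5-(methoxycarbonyl)-8-[(2S)-6-methylhept-5-en-2-yl]-5,6,7,8-tetrahydronaphthalene-2-carboxylic acid | COC(=O)[C@@H]1CC[C@@H]([C@@H](C)CCC=C(C)C)c2cc(C(=O)O)cc(OC)c12 | intermediate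
17 | (5R,8S)-5-(hydroxymethyl)-4-methoxy-8-[(2S)-6-methylhept-5-en-2-yl]-5,6,7,8-tetrahydronaphthalene-2-carboxylic acid | OC[C@@H]1CC[C@@H]([C@@H](C)CCC=C(C)C)c2cc(C(=O)O)cc(OC)c12 | intermediate
18 | (5R,8S)-4-hydroxy-5-(hydroxymethyl)-8-[(2S)-6-methylhept-5-en-2-yl]-5,6,7,8-tetrahydronaphthalene-2-carboxylic acid | OC[C@@H]1CC[C@@H]([C@@H](C)CCC=C(C)C)c2cc(C(=O)O)cc(O)c12 | intermediate
19 | (5R,8S)-4-acetoxy-5-(acetoxymethyl)-8-[(2S)-6-methylhept-5-en-2-yl]-5,6,7,8-tetrahydronaphthalene-2-carboxylic acid | CC(=O)OC[C@@H]1CC[C@@H]([C@@H](C)CCC=C(C)C)c2cc(C(=O)O)cc(OC(C)=O)c21 | target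

## Step count and risks

Total steps: 10. Longest linear sequence: 9 (steps 1–4 and 6–10; step 5 is a one-step branch).

**Step 6 (proposed new hydroallylation).** The risks are CuH reduction of the phosphate, proton quench of the benzylcopper by the acidic C1–H (pre-forming the ester enolate would remove it), and an unverified sense of induction at C11 for the E-phosphate. The fallback uses known chemistry, sets out from 8 and returns at 11. CuH-catalysed asymmetric hydroboration of 8 with pinacolborane (same ligand, same alkene face) gives the benzylic boronate methyl (1RS,4R)-8-methoxy-4-(4,4,5,5-tetramethyl-1,3,2-dioxaborolan-2-yl)-1,2,3,4-tetrahydronaphthalene-1-carboxylate F1. With the ester masked in situ as its lithium enolate (LDA, −78 °C), F1 is homologated with ethyl 2,4,6-triisopropylbenzoate lithiated by s-BuLi/(−)-sparteine; the 1,2-metallate shift retains C4 and the reagent sets C11, giving methyl (1RS,4S)-8-methoxy-4-[(1R)-1-(4,4,5,5-tetramethyl-1,3,2-dioxaborolan-2-yl)ethyl]-1,2,3,4-tetrahydronaphthalene-1-carboxylate F2. Zweifel olefination of F2 (vinylmagnesium bromide, then I2 and NaOMe) gives 11.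

**Step 7 (C1 control by equilibration).** The trans preference rests on peri strain and may be only moderate. The fallback sets C1 by catalyst control; it sets out from 14 (as its C1 epimer mixture) and returns at 14. Enolate dehydrogenation (LDA, then N-tert-butylbenzenesulfinimidoyl chloride) gives methyl (4S)-8-methoxy-4-[(2S)-6-methylhept-5-en-2-yl]-3,4-dihydronaphthalene-1-carboxylate F3. Saponification (LiOH) gives (4S)-8-methoxy-4-[(2S)-6-methylhept-5-en-2-yl]-3,4-dihydronaphthalene-1-carboxylic acid F4. Carboxylate-directed asymmetric hydrogenation with Ru(OAc)2(BINAP), which leaves the isolated trisubstituted olefin alone, gives (1R,4S)-8-methoxy-4-[(2S)-6-methylhept-5-en-2-yl]-1,2,3,4-tetrahydronaphthalene-1-carboxylic acid F5 with the BINAP enantiomer that delivers 1R. Re-esterification (MeI, K2CO3) returns 14.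

**Step 9 (one-pot ester reduction and O-demethylation).** The hydride demethylation may be slow or incomplete. The fallback sets out from 16 and returns at 18: reduce the ester with LiBH4 (THF/MeOH) and isolate the methyl ether alcohol 17, then cleave the aryl methyl ether with NaSEt in DMF at 120 °C (thiolate SN2) to give 18; new compounds: none F0.

## Further compounds

F1 | step 6 | methyl (1RS,4R)-8-methoxy-4-(4,4,5,5-tetramethyl-1,3,2-dioxaborolan-2-yl)-1,2,3,4-tetrahydronaphthalene-1-carboxylate | COC(=O)C1CC[C@@H](B2OC(C)(C)C(C)(C)O2)c2cccc(OC)c12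
F2 | step 6 | methyl (1RS,4S)-8-methoxy-4-[(1R)-1-(4,4,5,5-tetramethyl-1,3,2-dioxaborolan-2-yl)ethyl]-1,2,3,4-tetrahydronaphthalene-1-carboxylate | COC(=O)C1CC[C@@H]([C@@H](C)B2OC(C)(C)C(C)(C)O2)c2cccc(OC)c12
F3 | step 7 | methyl (4S)-8-methoxy-4-[(2S)-6-methylhept-5-en-2-yl]-3,4-dihydronaphthalene-1-carboxylate | COC(=O)C1=CC[C@@H]([C@@H](C)CCC=C(C)C)c2cccc(OC)c12
F4 | step 7 | (4S)-8-methoxy-4-[(2S)-6-methylhept-5-en-2-yl]-3,4-dihydronaphthalene-1-carboxylic acid | OC(=O)C1=CC[C@@H]([C@@H](C)CCC=C(C)C)c2cccc(OC)c12
F5 | step 7 | (1R,4S)-8-methoxy-4-[(2S)-6-methylhept-5-en-2-yl]-1,2,3,4-tetrahydronaphthalene-1-carboxylic acid | OC(=O)[C@@H]1CC[C@@H]([C@@H](C)CCC=C(C)C)c2cccc(OC)c12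
F0 | step 9 | none | none
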